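**Plan**
Cuts (labdane numbering): the O-acetyl and O-silyl groups come off first. The trans-diaxial C6/C7 oxygens are traced through a 6β,7β-epoxide to an 8-en-7-one. C9–C11 is cut (Stork–Danheiser transposition) to a trans-decalin-7,9-dione, then C5–C10 and C7–C8 are cut together, which opens both rings to an acyclic keto enimide. That chain is cut at C5=C6 (olefination) and at C1–C10 and C3–C4 (two enolate alkylations).
Forward order: a linear C14 chain is built, rings A and B close in one operation, the side chain is joined at C9, C6 and C7 are oxygenated, and the silyl group is removed.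
Enabling feature: in ring B, C9 lies between C8 and C10, and C6 lies between C5 and C7. With C9 as a ketone, C10 and C8 form a 1,3-dinucleophile facing the 1,3-dielectrophile C5=C6–C7(=O)X. C10 and C5 are already tied by the C1–C4 chain of ring A, and quaternary C4 rules out γ-deprotonation.
Stereochemistry: C5 comes from an (S)-4-benzyloxazolidinone that also serves as the leaving group at C7. C10 comes from a chair transition state (trans-decalin). C6 and C7 are set by substrate control (α-face hydroxylation, axial hydride) and then both inverted through the β-epoxide. The 13E alkene is bought with the enynol starting material.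

Key step: step 7

Assumption: the SMILES is read as (5S,6S,7S,10S)-6β,7α-diacetoxylabda-8,13E-dien-15-ol (trans-decalin, both acetates axial); labdane numbering and α/β (β = face of the C10 methyl) are used for all compounds.

**Step 1**
Reactants: 1 ethyl isobutyrate; 2 propane-1,3-diyl dibromide (1,3-dibromopropane)
Product: 4 ethyl 5-bromo-2,2-dimethylpentanoate, via lithium ester enolate 3 (not isolated)
Conditions: LiN(i-Pr)2 (commercial solution), THF, −78 °C; then 2 (3 equiv), −78 to 23 °C
Reagents that add atoms: lithium diisopropylamide CC(C)[N-]C(C)C.[Li+] (its lithium stays only in 3)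
Why: Alkylation of a fully substituted ester enolate with a primary bromide (SN2) builds quaternary C4 with its gem-dimethyl group, excess dibromide holding back double alkylation, and no stereocentre is formed.

**Step 2**
Reactants: 5 pentan-3-one; 4 ethyl 5-bromo-2,2-dimethylpentanoate
Product: 7 ethyl 2,2,6-trimethyl-7-oxononanoate, via lithium ketone enolate 6 (not isolated)
Conditions: LiN(i-Pr)2, THF, −78 °C; then DMPU, 4, −78 to 23 °C
Reagents that add atoms: lithium diisopropylamide CC(C)[N-]C(C)C.[Li+] (its lithium stays only in 6)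
Why: Ketone enolate alkylation (SN2) joins C10 to C1, the neopentyl-type ester of 4 resisting Claisen attack, and the new stereocentre (future C10) may stay racemic because step 7 erases it by enolisation.

**Step 3**
Reactants: 7 ethyl 2,2,6-trimethyl-7-oxononanoate
Product: 8 diol 2,2,6-trimethylnonane-1,7-diol
Conditions: LiAlH4, Et2O, 0 to 23 °C; aqueous NaOH work-up
Reagents that add atoms: none
Why: Exhaustive LiAlH4 reduction of ester and ketone sidesteps any chemoselectivity question, and the new carbinol stereocentre is of no consequence because step 4 removes it.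

**Step 4**
Reactants: 8 diol 2,2,6-trimethylnonane-1,7-diol
Product: 9 keto aldehyde 2,2,6-trimethyl-7-oxononanal
Conditions: Dess–Martin periodinane (2.4 equiv), CH2Cl2, 23 °C
Reagents that add atoms: none
Why: Dess–Martin oxidation takes both alcohols to the carbonyl level in one operation, and the aldehyde cannot enolise or epimerise since its α-carbon (future C4) is quaternary.

**Step 5**
Reactants: 10 (S)-4-benzyloxazolidin-2-one; 11 diethylphosphonoacetic acid
Product: 12 diethyl {2-[(S)-4-benzyl-2-oxooxazolidin-3-yl]-2-oxoethyl}phosphonate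
Conditions: DCC, DMAP (cat.), CH2Cl2, 0 to 23 °C
Reagents that add atoms: none
Why: Carbodiimide and DMAP mediated N-acylation of an oxazolidinone (Steglich-type coupling) gives the olefination reagent without touching the auxiliary stereocentre.

**Step 6**
Reactants: 9 keto aldehyde 2,2,6-trimethyl-7-oxononanal; 12 phosphonate imide
Product: 13 (S)-4-benzyl-3-[(E)-4,4,8-trimethyl-9-oxoundec-2-enoyl]oxazolidin-2-one
Conditions: LiCl, i-Pr2NEt, MeCN, 23 °C
Reagents that add atoms: none
Why: Horner–Wadsworth–Emmons olefination under Masamune–Roush conditions reacts with the aldehyde only, leaves the ketone unenolised and gives the (E)-enimide (C5=C6) as expected for a stabilised phosphonate and a bulky aldehyde.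

**Step 7**
Reactants: 13 (S)-4-benzyl-3-[(E)-4,4,8-trimethyl-9-oxoundec-2-enoyl]oxazolidin-2-one
Product: 15 (4aS,8aS)-2,5,5,8a-tetramethylhexahydronaphthalene-1,3(2H,4H)-dione (trans-decalin-7,9-dione in labdane numbering), via Michael adduct 14 (not isolated)
Conditions: MgBr2·OEt2 (3 equiv), i-Pr2NEt (4 equiv), CH2Cl2 (0.02 M), 23 to 40 °C; then 1 M HCl
Reagents that add atoms: none
Why: Proposed new method: MgBr2 chelates the two imide carbonyls of 13 and i-Pr2NEt enolises the magnesium-bound ethyl ketone reversibly; the C10 enolate adds to C5 of the activated enimide (C5–C10 bond, ring A) to give 14 after proton transfer, and the C8 enolate of 14 then attacks the acyl carbon C7 and expels the oxazolidinone (C7–C8 bond, ring B), the magnesium 1,3-diketonate being the thermodynamic sink. The closest known reaction types are the base-mediated consecutive Michael–Claisen [3+3] synthesis of cyclohexane-1,3-diones from ketones and enoates, the MgBr2/amine soft-enolisation C-acylation of ketones and chelate-controlled conjugate additions to N-enoyl oxazolidinones, and what is new is their union in one intramolecular event in which the auxiliary is activator, stereocontroller and leaving group. Ring A closes in the 6-(enolexo)-exo-trig mode and ring B in the 6-(enolendo)-exo-trig mode. C5 is controlled by the benzyl group of the auxiliary, which covers one face of the chelated s-cis (E)-enoyl unit so that C10 bonds to the other face (5S), and C10 is controlled relative to C5 by a chair transition state with C6 and C9 equatorial and the C10 methyl axial and anti to H5 (10S, trans-decalin), while C8 is enolised and of no consequence. The step needs the hindered C10 enolate to win over the C8 enolate, no deconjugation and no intermolecular reaction: addition through C8 would need an eight-membered ring and enolisation is reversible, quaternary C4 leaves no γ-hydrogen, and its gem-dimethyl group together with high dilution favours ring closure.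

**Step 8**
Reactants: 15 trans-decalin-7,9-dione
Product: 16 (4aS,8aS)-3-isobutoxy-2,5,5,8a-tetramethyl-4a,5,6,7,8,8a-hexahydronaphthalen-1(4H)-one (C7 isobutyl enol ether with the C9 ketone free)
Conditions: i-BuOH, p-TsOH·H2O (cat.), toluene, reflux, Dean–Stark trap
Reagents that add atoms: isobutanol CC(C)CO
Why: Acid-catalysed enol etherification of the unsymmetrical 1,3-dione under equilibrating conditions should place the alkoxy group at the less hindered C7 and keep the carbonyl at C9 beside quaternary C10, as is known for 4,4-disubstituted cyclohexane-1,3-diones, and C5 and C10 are not affected.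

**Step 9**
Reactants: 17 (E)-3-methylpent-2-en-4-yn-1-ol
Product: 18 (E)-tert-butyl[(3-methylpent-2-en-4-yn-1-yl)oxy]diphenylsilane
Conditions: TBDPSCl, imidazole, CH2Cl2, 0 to 23 °C
Reagents that add atoms: tert-butyl(chloro)diphenylsilane CC(C)(C)[Si](Cl)(c1ccccc1)c1ccccc1
Why: Standard silylation of a primary allylic alcohol, the tert-butyldiphenylsilyl group being chosen to survive t-BuLi, aqueous HCl, acetic acid and carbonate in later steps.

**Step 10**
Reactants: 18 silyl enyne
Product: 19 (E)-tert-butyl[(3-methylpenta-2,4-dien-1-yl)oxy]diphenylsilane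
Conditions: H2 (1 atm), Pd/CaCO3 poisoned with Pb(OAc)2, quinoline, hexane, 23 °C
Reagents that add atoms: none
Why: Semihydrogenation of the terminal alkyne over lead-poisoned palladium stops at the vinyl group and leaves the trisubstituted (E)-alkene untouched.

**Step 11**
Reactants: 19 silyl diene
Product: 21 (E)-5-(tert-butyldiphenylsilyloxy)-3-methylpent-3-en-1-ol, via B-alkyl-9-BBN 20 (not isolated)
Conditions: 9-BBN, THF, 0 to 23 °C; then NaOH, H2O2, 0 °C
Reagents that add atoms: hydrogen peroxide OO; 9-borabicyclo[3.3.1]nonane B1C2CCCC1CCC2 (stays only in 20)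
Why: Hydroboration–oxidation in which bulky 9-BBN selects the monosubstituted terminus of the 1,3-diene and places boron on the end carbon (future C11), so that the (E)-alkene geometry is kept.

**Step 12**
Reactants: 21 homoallylic alcohol
Product: 22 (E)-tert-butyl[(5-iodo-3-methylpent-2-en-1-yl)oxy]diphenylsilane
Conditions: I2, PPh3, imidazole, CH2Cl2, 0 °C
Reagents that add atoms: iodine [I][I]
Why: Appel-type iodination (PPh3, I2, imidazole) converts the primary alcohol by SN2 displacement under neutral conditions that spare the silyl ether and the alkene.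

**Step 13**
Reactants: 22 homoallylic iodide; 16 C7 isobutyl enol ether
Product: 25 silyl-protected labda-8,13E-dien-7-one (15-OTBDPS), via homoallyl-lithium 23 (not isolated), via lithium carbinolate 24 (not isolated)
Conditions: 22, t-BuLi (2.1 equiv), Et2O–pentane, −78 °C; then 16, −78 to 0 °C; then 1 M HCl, THF, 23 °C
Reagents that add atoms: tert-butyllithium [Li]C(C)(C)C (its lithium stays only in 23 and 24)
Why: Stork–Danheiser transposition, in which iodine–lithium exchange gives 23, 1,2-addition to the C9 carbonyl of the vinylogous ester gives 24 and acid then ionises the tertiary allylic carbinol and hydrolyses the enol ether, so that the C9–C11 bond, the tetrasubstituted C8=C9 alkene and the C7 ketone arise together and the transient C9 stereocentre vanishes.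

**Step 14**
Reactants: 25 silyl-protected labda-8,13E-dien-7-one
Product: 27 6α-hydroxy enone (6α-hydroxy-15-OTBDPS-labda-8,13E-dien-7-one), via potassium dienolate 26 (not isolated)
Conditions: KN(SiMe3)2, THF, −78 °C; then 2-(phenylsulfonyl)-3-phenyloxaziridine, −78 °C; then AcOH
Reagents that add atoms: 2-(phenylsulfonyl)-3-phenyloxaziridine O=S(=O)(N1OC1c1ccccc1)c1ccccc1; potassium hexamethyldisilazide C[Si](C)(C)[N-][Si](C)(C)C.[K+] (its potassium stays only in 26)
Why: Davis oxidation of the kinetic cross-conjugated (C6) enolate, in which the oxaziridine should approach the α-face because the β-face of C6 is screened by the syn-axial methyl groups on C4 and C10, which sets the equatorial 6α-hydroxyl and spares both alkenes.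

**Step 15**
Reactants: 27 6α-hydroxy enone
Product: 28 6α-mesyloxy enone
Conditions: MsCl, Et3N, CH2Cl2, 0 °C
Reagents that add atoms: methanesulfonyl chloride CS(=O)(=O)Cl
Why: Routine mesylation of the unhindered equatorial 6α-alcohol with retention at C6 turns it into the leaving group for the inversion in step 16.

**Step 16**
Reactants: 28 6α-mesyloxy enone
Product: 30 6β,7β-epoxide (6β,7β-epoxy-15-OTBDPS-labda-8,13E-diene), via hydroxy mesylate 29 (not isolated)
Conditions: NaBH4, CeCl3·7H2O, MeOH–THF, −40 °C; aqueous work-up; then K2CO3, MeOH, 23 to 45 °C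
Reagents that add atoms: none
Why: Luche reduction should deliver hydride axially from the α-face to give the pseudo-equatorial 7β-alcohol 29, whose alkoxide then displaces the 6α-mesylate from the β-face (3-exo-tet SN2 with inversion at C6, through a boat-like ring B as in the closure of trans-diequatorial sugar sulfonates to anhydro sugars) to give the 6β,7β-epoxide.

**Step 17**
Reactants: 30 6β,7β-epoxide
Product: 31 7α-acetoxy-6β-alcohol (15-OTBDPS)
Conditions: AcOH, NaOAc (buffer), 23 °C
Reagents that add atoms: acetic acid CC(=O)O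
Why: Acetolysis of a vinyl epoxide, in which acetate should attack the allylic C7 from the open α-face with inversion, the regiochemistry being backed at once by allylic activation, by the Fürst–Plattner rule (trans-diaxial 6β-OH and 7α-OAc) and by the shielding of C6.

**Step 18**
Reactants: 31 7α-acetoxy-6β-alcohol
Product: 32 6β,7α-diacetate (15-OTBDPS)
Conditions: Ac2O, DMAP (cat.), pyridine, 50 °C
Reagents that add atoms: acetic anhydride CC(=O)OC(C)=O
Why: DMAP-catalysed acetylation with warming is the usual answer to hindered axial 6β-alcohols of labdanes, proceeds with retention and makes any 7-to-6 acetyl shift harmless because both positions end as acetates.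

**Step 19**
Reactants: 32 6β,7α-diacetate (15-OTBDPS)
Product: 33 (5S,6S,7S,10S)-6β,7α-diacetoxylabda-8,13E-dien-15-ol (CNP0187815.1)
Conditions: Bu4NF, AcOH, THF, 0 to 23 °C
Reagents that add atoms: none
Why: Fluoride cleavage of the silyl ether, buffered with acetic acid so that no alkoxide can hydrolyse or shift the acetates, frees the primary allylic alcohol without touching any stereocentre.

**Compound list**
1 | ethyl isobutyrate | CCOC(=O)C(C)C | starting material
2 | 1,3-dibromopropane | BrCCCBr | starting material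
3 | lithium enolate of ethyl isobutyrate | CCOC([O-])=C(C)C.[Li+] | intermediate
4 | ethyl 5-bromo-2,2-dimethylpentanoate | CCOC(=O)C(C)(C)CCCBr | intermediate
5 | pentan-3-one | CCC(=O)CC | starting material
6 | lithium enolate of pentan-3-one (E/Z mixture) | CC=C([O-])CC.[Li+] | intermediate
7 | ethyl 2,2,6-trimethyl-7-oxononanoate (racemic) | CCOC(=O)C(C)(C)CCCC(C)C(=O)CC | intermediate
8 | 2,2,6-trimethylnonane-1,7-diol (diastereomer mixture) | CCC(O)C(C)CCCC(C)(C)CO | intermediate
9 | 2,2,6-trimethyl-7-oxononanal (racemic) | CCC(=O)C(C)CCCC(C)(C)C=O | intermediate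
10 | (S)-4-benzyloxazolidin-2-one | O=C1N[C@@H](Cc2ccccc2)CO1 | starting material
11 | diethylphosphonoacetic acid | CCOP(=O)(CC(=O)O)OCC | starting material
12 | diethyl {2-[(S)-4-benzyl-2-oxooxazolidin-3-yl]-2-oxoethyl}phosphonate | CCOP(=O)(OCC)CC(=O)N1[C@@H](Cc2ccccc2)COC1=O | intermediate
13 | (S)-4-benzyl-3-[(E)-4,4,8-trimethyl-9-oxoundec-2-enoyl]oxazolidin-2-one (both epimers at the ketone α-carbon) | CCC(=O)C(C)CCCC(C)(C)/C=C/C(=O)N1[C@@H](Cc2ccccc2)COC1=O | intermediate
14 | (S)-4-benzyl-3-{2-[(1S,2S)-2,6,6-trimethyl-2-propanoylcyclohexyl]acetyl}oxazolidin-2-one | CCC(=O)[C@@]1(C)CCCC(C)(C)[C@@H]1CC(=O)N1[C@@H](Cc2ccccc2)COC1=O | intermediate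
15 | (4aS,8aS)-2,5,5,8a-tetramethylhexahydronaphthalene-1,3(2H,4H)-dione (C8 epimers and enol) | CC1C(=O)C[C@H]2C(C)(C)CCC[C@]2(C)C1=O | intermediate
16 | (4aS,8aS)-3-isobutoxy-2,5,5,8a-tetramethyl-4a,5,6,7,8,8a-hexahydronaphthalen-1(4H)-one | CC1=C(OCC(C)C)C[C@H]2C(C)(C)CCC[C@]2(C)C1=O | intermediate
17 | (E)-3-methylpent-2-en-4-yn-1-ol | C#C/C(C)=C/CO | starting material
18 | (E)-tert-butyl[(3-methylpent-2-en-4-yn-1-yl)oxy]diphenylsilane | C#C/C(C)=C/CO[Si](c1ccccc1)(c1ccccc1)C(C)(C)C | intermediate
19 | (E)-tert-butyl[(3-methylpenta-2,4-dien-1-yl)oxy]diphenylsilane | C=C/C(C)=C/CO[Si](c1ccccc1)(c1ccccc1)C(C)(C)C | intermediate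
20 | 9-[(E)-5-(tert-butyldiphenylsilyloxy)-3-methylpent-3-en-1-yl]-9-borabicyclo[3.3.1]nonane | B1(CC/C(C)=C/CO[Si](c3ccccc3)(c3ccccc3)C(C)(C)C)C2CCCC1CCC2 | intermediate
21 | (E)-5-(tert-butyldiphenylsilyloxy)-3-methylpent-3-en-1-ol | OCC/C(C)=C/CO[Si](c1ccccc1)(c1ccccc1)C(C)(C)C | intermediate
22 | (E)-tert-butyl[(5-iodo-3-methylpent-2-en-1-yl)oxy]diphenylsilane | ICC/C(C)=C/CO[Si](c1ccccc1)(c1ccccc1)C(C)(C)C | intermediate
23 | (E)-5-(tert-butyldiphenylsilyloxy)-3-methylpent-3-en-1-yllithium | [Li]CC/C(C)=C/CO[Si](c1ccccc1)(c1ccccc1)C(C)(C)C | intermediate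
24 | lithium alkoxide of the C9 tertiary carbinol from 16 and 23 (C9 configuration of no consequence) | CC1=C(OCC(C)C)C[C@H]2C(C)(C)CCC[C@]2(C)C1([O-])CC/C(C)=C/CO[Si](c3ccccc3)(c3ccccc3)C(C)(C)C.[Li+] | intermediate
25 | 15-(tert-butyldiphenylsilyloxy)labda-8,13E-dien-7-one | CC1=C(CC/C(C)=C/CO[Si](c3ccccc3)(c3ccccc3)C(C)(C)C)[C@@]2(C)CCCC(C)(C)[C@@H]2CC1=O | intermediate
26 | potassium 6,8-dien-7-olate of 25 | CC1=C(CC/C(C)=C/CO[Si](c3ccccc3)(c3ccccc3)C(C)(C)C)[C@@]2(C)CCCC(C)(C)[C@@H]2C=C1[O-].[K+] | intermediate
27 | 6α-hydroxy-15-(tert-butyldiphenylsilyloxy)labda-8,13E-dien-7-one | CC1=C(CC/C(C)=C/CO[Si](c3ccccc3)(c3ccccc3)C(C)(C)C)[C@@]2(C)CCCC(C)(C)[C@@H]2[C@@H](O)C1=O | intermediate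
28 | 6α-mesyloxy-15-(tert-butyldiphenylsilyloxy)labda-8,13E-dien-7-one | CC1=C(CC/C(C)=C/CO[Si](c3ccccc3)(c3ccccc3)C(C)(C)C)[C@@]2(C)CCCC(C)(C)[C@@H]2[C@@H](OS(C)(=O)=O)C1=O | intermediate
29 | 6α-mesyloxy-15-(tert-butyldiphenylsilyloxy)labda-8,13E-dien-7β-ol | CC1=C(CC/C(C)=C/CO[Si](c3ccccc3)(c3ccccc3)C(C)(C)C)[C@@]2(C)CCCC(C)(C)[C@@H]2[C@@H](OS(C)(=O)=O)[C@@H]1O | intermediate
30 | 6β,7β-epoxy-15-(tert-butyldiphenylsilyloxy)labda-8,13E-diene | CC1=C(CC/C(C)=C/CO[Si](c4ccccc4)(c4ccccc4)C(C)(C)C)[C@@]2(C)CCCC(C)(C)[C@@H]2[C@@H]3O[C@H]13 | intermediate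
31 | 7α-acetoxy-15-(tert-butyldiphenylsilyloxy)labda-8,13E-dien-6β-ol | CC1=C(CC/C(C)=C/CO[Si](c3ccccc3)(c3ccccc3)C(C)(C)C)[C@@]2(C)CCCC(C)(C)[C@@H]2[C@H](O)[C@H]1OC(C)=O | intermediate
32 | 6β,7α-diacetoxy-15-(tert-butyldiphenylsilyloxy)labda-8,13E-diene | CC1=C(CC/C(C)=C/CO[Si](c3ccccc3)(c3ccccc3)C(C)(C)C)[C@@]2(C)CCCC(C)(C)[C@@H]2[C@H](OC(C)=O)[C@H]1OC(C)=O | intermediate
33 | (5S,6S,7S,10S)-6β,7α-diacetoxylabda-8,13E-dien-15-ol (CNP0187815.1) | CC(=O)O[C@@H]1[C@@H](OC(C)=O)C(C)=C(CC/C(C)=C/CO)[C@@]2(C)CCCC(C)(C)[C@H]12 | target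

**Count and risks**
Total steps: 19. Longest linear sequence: 14 (steps 1–4, 6–8, 13–19).

Step 7 (most at risk).
- The magnesium enolate may be too weak a nucleophile for the neopentyl β-carbon C5.
- The sequence may stall at the chelated imide enolate before the acyl transfer.
- Incomplete chelation may erode the facial selectivity, or the trans/cis selectivity of the ring fusion.

The fallback uses known chemistry, sets out from 9 and comes back at 25. Horner–Wadsworth–Emmons reaction of 9 with trimethyl phosphonoacetate (LiCl, DBU, MeCN) should give methyl (E)-4,4,8-trimethyl-9-oxoundec-2-enoate F1. t-BuOK in THF, the established consecutive Michael–Claisen conditions, should close it to the racemic trans-decalin-7,9-dione F2. (−)-Menthol with p-TsOH in toluene (Dean–Stark trap) should turn F2 into two diastereomeric C7 enol ethers, the (5S,10S) menthyl enol ether F3 and the (5R,10R) menthyl enol ether F4, to be separated by crystallisation or chromatography. F3 then takes the place of 16 in step 13 and should give 25.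

Step 16.
- Hydride delivery may not be fully axial.
- From the diequatorial arrangement, the C7 alkoxide may trigger migration of C8 with ring contraction in place of epoxide closure.

The fallback inverts the two centres separately, sets out from 27 and comes back at 31.
- Et3SiCl and imidazole should give the 6α-triethylsilyl ether F5.
- NaBH4 with CeCl3·7H2O should give the 7β-alcohol F6.
- A Mitsunobu reaction (PPh3, DIAD, AcOH) should invert allylic C7 to the 7α-acetate F7.
- PPTS in MeOH should remove only the triethylsilyl group to give the 6α-alcohol F8.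
- Dess–Martin oxidation should give the 7α-acetoxy 6-ketone F9.
- NaBH4, attacking the C6 carbonyl from the open α-face as is usual for 6-oxolabdanes, should give 31.

Step 13.
- The basic organolithium may deprotonate C6 of the vinylogous ester rather than add to the C9 carbonyl, which sits between C8 and quaternary C10.
- The functionalised homoallyl-lithium may destroy itself by cyclopropane-forming expulsion of silanolate.

The fallback builds the side chain stepwise from a sturdier and less basic nucleophile, sets out from 16 and comes back at 25.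
- BrMgCH2CH2C(OCH2CH2O)CH3 (from commercial 2-(2-bromoethyl)-2-methyl-1,3-dioxolane and Mg), premixed with anhydrous CeCl3 and followed by 1 M HCl, should give 14,15-dinorlabd-8-ene-7,13-dione F10.
- Horner–Wadsworth–Emmons reaction with triethyl phosphonoacetate and NaH at the unhindered methyl ketone should give ethyl 7-oxolabda-8,13E-dien-15-oate F11, the Z isomer being removed by chromatography.
- i-Bu2AlH should reduce ester and ketone to labda-8,13E-diene-7,15-diol F12.
- TBDPSCl and imidazole should select the primary alcohol to give the 15-silyl ether 7-alcohol F13.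
- MnO2 should oxidise the remaining allylic alcohol to 25.

**Further compounds**
F1 | step 7 | methyl (E)-4,4,8-trimethyl-9-oxoundec-2-enoate | CCC(=O)C(C)CCCC(C)(C)/C=C/C(=O)OC
F2 | step 7 | racemic trans-2,5,5,8a-tetramethylhexahydronaphthalene-1,3(2H,4H)-dione (both enantiomers) | CC1C(=O)C[C@H]2C(C)(C)CCC[C@]2(C)C1=O.CC1C(=O)C[C@@H]2C(C)(C)CCC[C@@]2(C)C1=O
F3 | step 7 | (5S,10S) C7 (−)-menthyl enol ether of the dione | CC(C)[C@@H]1CC[C@@H](C)C[C@H]1OC2=C(C)C(=O)[C@@]3(C)CCCC(C)(C)[C@@H]3C2
F4 | step 7 | (5R,10R) C7 (−)-menthyl enol ether of the dione | CC(C)[C@@H]1CC[C@@H](C)C[C@H]1OC2=C(C)C(=O)[C@]3(C)CCCC(C)(C)[C@H]3C2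
F5 | step 16 | 6α-triethylsilyloxy-15-(tert-butyldiphenylsilyloxy)labda-8,13E-dien-7-one | CC1=C(CC/C(C)=C/CO[Si](c3ccccc3)(c3ccccc3)C(C)(C)C)[C@@]2(C)CCCC(C)(C)[C@@H]2[C@@H](O[Si](CC)(CC)CC)C1=O
F6 | step 16 | 6α-triethylsilyloxy-15-(tert-butyldiphenylsilyloxy)labda-8,13E-dien-7β-ol | CC1=C(CC/C(C)=C/CO[Si](c3ccccc3)(c3ccccc3)C(C)(C)C)[C@@]2(C)CCCC(C)(C)[C@@H]2[C@@H](O[Si](CC)(CC)CC)[C@@H]1O
F7 | step 16 | 7α-acetoxy-6α-triethylsilyloxy-15-(tert-butyldiphenylsilyloxy)labda-8,13E-diene | CC1=C(CC/C(C)=C/CO[Si](c3ccccc3)(c3ccccc3)C(C)(C)C)[C@@]2(C)CCCC(C)(C)[C@@H]2[C@@H](O[Si](CC)(CC)CC)[C@H]1OC(C)=O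
F8 | step 16 | 7α-acetoxy-15-(tert-butyldiphenylsilyloxy)labda-8,13E-dien-6α-ol | CC1=C(CC/C(C)=C/CO[Si](c3ccccc3)(c3ccccc3)C(C)(C)C)[C@@]2(C)CCCC(C)(C)[C@@H]2[C@@H](O)[C@H]1OC(C)=O
F9 | step 16 | 7α-acetoxy-15-(tert-butyldiphenylsilyloxy)labda-8,13E-dien-6-one | CC1=C(CC/C(C)=C/CO[Si](c3ccccc3)(c3ccccc3)C(C)(C)C)[C@@]2(C)CCCC(C)(C)[C@@H]2C(=O)[C@H]1OC(C)=O
F10 | step 13 | 14,15-dinorlabd-8-ene-7,13-dione | CC1=C(CCC(C)=O)[C@@]2(C)CCCC(C)(C)[C@@H]2CC1=O
F11 | step 13 | ethyl 7-oxolabda-8,13E-dien-15-oate | CC1=C(CC/C(C)=C/C(=O)OCC)[C@@]2(C)CCCC(C)(C)[C@@H]2CC1=O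
F12 | step 13 | labda-8,13E-diene-7,15-diol (C7 epimers, of no consequence) | CC1=C(CC/C(C)=C/CO)[C@@]2(C)CCCC(C)(C)[C@@H]2CC1O
F13 | step 13 | 15-(tert-butyldiphenylsilyloxy)labda-8,13E-dien-7-ol (C7 epimers, of no consequence) | CC1=C(CC/C(C)=C/CO[Si](c3ccccc3)(c3ccccc3)C(C)(C)C)[C@@]2(C)CCCC(C)(C)[C@@H]2CC1O
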